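**Strategy.** The plan disconnects O1–C2 of the lower unit's pyran (C) ring. Its C4 lies para to O7 and ortho to O1 on the lower A ring, so a C4 carbinol of either configuration loses water to one o-quinone methide, O1=C8a–C4a=C4–C3=C2. A chiral Brønsted acid steers its oxa-6π closure, funnelling both epimers of an open-chain allylic alcohol into one (2S)-flav-3-ene. That precursor is a reduced 2'-hydroxychalcone whose B ring already carries the complete upper robinetinidol unit at C2'. Dihydroxylation of C3=C4 anti to the C2 aryl group then gives the 2,3-trans-3,4-cis triad directly.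

Key step: step 9

Assumption: 1, 5 and 11 are taken as catalogue compounds, and the acid catalyst is taken in whichever antipode is matched with the ortho-flavanyl group for the (2S)-flavene (both antipodes are equally available).

Step 1
Reactants: 1 (+)-dihydrorobinetin
Product: 2 (+)-leucorobinetinidin
Conditions: NaBH4, EtOH, 0 °C to rt, Ar; dilute AcOH to pH 6
Reagents that add atoms: none
Why: Borohydride reduction of a trans-dihydroflavonol, in which axial hydride attack on C4=O should give mainly the all-equatorial 2,3-trans-3,4-trans diol (4R), while C2 and C3 come unchanged from the chiral pool and C4 is erased again in step 4.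

Step 2
Reactants: 2 (+)-leucorobinetinidin
Product: 4 hexa-O-benzyl-leucorobinetinidin, via tetra-O-benzyl diol 3 (not isolated)
Conditions: BnBr, K2CO3, DMF, rt, Ar; then NaH, 0 °C to rt (one pot)
Reagents that add atoms: benzyl bromide BrCc1ccccc1
Why: Two-stage Williamson etherification in which the carbonate caps the four phenols before any strong base is present (so no quinone methide can open the ring or epimerise C2) and NaH then alkylates O3 and O4, which makes O3 inert and turns O4 into a leaving group.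

Step 3
Reactants: 5 3,4,5-tris(benzyloxy)benzaldehyde
Product: 7 3,4,5-tris(benzyloxy)phenol, via aryl formate 6 (not isolated)
Conditions: mCPBA, CH2Cl2, rt; then cat. K2CO3, MeOH, rt
Reagents that add atoms: mCPBA (3-chloroperoxybenzoic acid) OOC(=O)c1cccc(Cl)c1
Why: Baeyer–Villiger (Dakin-type) oxidation with migration of the electron-rich aryl group, followed by transesterification of the formate, gives a phenol whose C2/C6 positions are activated in the phloroglucinol manner by three oxygens.

Step 4
Reactants: 4 hexa-O-benzyl-leucorobinetinidin; 7 3,4,5-tris(benzyloxy)phenol (2 equiv)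
Product: 8 4α-arylflavan phenol
Conditions: TMSOTf (0.2 equiv), CH2Cl2, −78 to −40 °C, slow addition of 4
Reagents that add atoms: none
Why: Friedel–Crafts arylation through the flavan-4-yl cation (loss of the 4-benzyloxy group, stabilised by O7 and O1), in which the ortho position of phenol 7 is far more nucleophilic than the resorcinol-type A rings (so self-condensation is outrun) and attacks anti to the 3-benzyloxy group to set C4 as 4α (4S, 3,4-trans).

Step 5
Reactants: 8 4α-arylflavan phenol
Product: 9 aryl triflate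
Conditions: Tf2O, pyridine, CH2Cl2, 0 °C
Reagents that add atoms: triflic anhydride O=S(=O)(OS(=O)(=O)C(F)(F)F)C(F)(F)F
Why: O-Sulfonylation of the only free hydroxyl group turns the activating phenol into a cross-coupling handle at the future C1' and deactivates the ring against acid cleavage of the new C4–C2' bond.

Step 6
Reactants: 9 aryl triflate
Product: 10 aryl aldehyde
Conditions: Pd(OAc)2, dppp, CO/H2 (1:1, 20 bar), pyridine, DMF, 90 °C
Reagents that add atoms: carbon monoxide [C-]#[O+]
Why: Palladium-catalysed reductive carbonylation (formylation) of an aryl triflate with synthesis gas replaces C–O by C–CHO, and the homogeneous phosphine catalyst leaves benzyl ethers and all stereocentres untouched.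

Step 7
Reactants: 10 aryl aldehyde; 11 1-[4-(benzyloxy)-2-hydroxyphenyl]ethanone
Product: 12 (E)-2'-hydroxychalcone
Conditions: KOH, EtOH–THF, rt
Reagents that add atoms: none
Why: Claisen–Schmidt condensation with E1cB dehydration gives the (E)-enone, and the upper unit is base-stable because all its phenols and O3 are ethers (no quinone methide, no oxa-Michael attack of O3 on the enone).

Step 8
Reactants: 12 (E)-2'-hydroxychalcone
Product: 13 allylic alcohol (both C4 epimers)
Conditions: DIBAL-H (3 equiv), CH2Cl2, −78 °C; aq Rochelle salt; crude product kept cold, no chromatography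
Reagents that add atoms: none
Why: Selective 1,2-reduction of the enone by DIBAL-H through the aluminium phenoxide chelate gives the carbinol at the future C4 deliberately without stereocontrol, and the non-acidic work-up avoids premature dehydration.

Step 9
Reactants: 13 allylic alcohol (both C4 epimers)
Product: 15 (2S)-flav-3-ene, via o-quinone methide 14 (not isolated)
Conditions: 3,3'-bis(2,4,6-triisopropylphenyl)-BINOL N-triflylphosphoramide (10 mol %) in the antipode that leads to the (2S)-flavene, 4 Å MS, toluene, −60 °C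
Reagents that add atoms: none
Why: The strong chiral acid protonates the C4 hydroxyl of either epimer of 13 and water leaves with the push of O7 (para) and O1–H (ortho), giving the 1,3-diarylallyl cation that is deprotonated at O1 to the planar o-quinone methide 14, so the C4 stereocentre is erased and both epimers converge. After rotation about the C3–C4 single bond of 14 the pyran ring closes by a disrotatory oxa-6π electrocyclisation (formally a 6-endo-trig SN1' allylic etherification) that makes O1–C2 and leaves C3=C4. The closest known reaction type is the chiral Brønsted acid (contact ion pair) catalysed intramolecular allylic substitution of o-hydroxyaryl allylic alcohols to 2H-chromenes, whose achiral version is the classical flav-3-ene synthesis from reduced 2'-hydroxychalcones. The single new stereocentre C2 is controlled by the phosphoramide anion, which stays hydrogen-bonded to O1 and shields one face of C2 with its 3,3'-aryl groups, so that the aryl group ends up on the α face (2S). The step needs O1 to win over every other nucleophile and the catalysed path to win over background closure: O3 of the upper unit is a benzyl ether and cannot close the competing six-membered isochroman on C2, attack of O1 at C4 would give a four-membered ring, and acid-free crude 13, sieves and low temperature hold back uncatalysed closure and re-ionisation of 15.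

Step 10
Reactants: 15 (2S)-flav-3-ene
Product: 16 nona-O-benzyl 3,4-cis-diol
Conditions: OsO4 (5 mol %), NMO, acetone–THF–H2O, rt; aq Na2SO3
Reagents that add atoms: osmium tetroxide O=[Os](=O)(=O)=O; N-methylmorpholine N-oxide C[N+]1([O-])CCOCC1; water O
Why: Catalytic OsO4/NMO syn-dihydroxylation, in which the [3+2] addition takes the face of C3=C4 anti to the very bulky C2 aryl group and so sets C3 (S) and C4 (S) cis to each other and trans to the aryl group under neutral conditions that do not ionise the new benzylic alcohol.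

Step 11
Reactants: 16 nona-O-benzyl 3,4-cis-diol
Product: 17 target, robinetinidol-(4α→2')-(2R,3S,4S)-leucorobinetinidin
Conditions: H2 (1 atm), Pd(OH)2/C, THF–MeOH, rt, strictly neutral, stopped at complete debenzylation; filtration under Ar
Reagents that add atoms: none
Why: Catalytic hydrogenolysis removes the eight aryl benzyl ethers and the 3-O-benzyl ether, while the hindered ring C2–O1 bonds and, in the absence of acid, the secondary benzylic C4–OH should persist as they do in debenzylations of p-hydroxyphenyl carbinols, so no stereocentre is touched.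

**Compound list**

1 | (+)-dihydrorobinetin, (2R,3R)-3,7-dihydroxy-2-(3,4,5-trihydroxyphenyl)chroman-4-one | Oc1ccc2c(c1)O[C@H](c1cc(O)c(O)c(O)c1)[C@@H](O)C2=O | starting material
2 | (+)-leucorobinetinidin, (2R,3S,4R)-2-(3,4,5-trihydroxyphenyl)chroman-3,4,7-triol | Oc1ccc2c(c1)O[C@H](c1cc(O)c(O)c(O)c1)[C@@H](O)[C@@H]2O | intermediate
3 | (2R,3S,4R)-7-(benzyloxy)-2-[3,4,5-tris(benzyloxy)phenyl]chroman-3,4-diol | c1ccccc1COc1ccc2c(c1)O[C@H](c1cc(OCc3ccccc3)c(OCc3ccccc3)c(OCc3ccccc3)c1)[C@@H](O)[C@@H]2O | intermediate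
4 | (2R,3S,4R)-3,4,7-tris(benzyloxy)-2-[3,4,5-tris(benzyloxy)phenyl]chroman | c1ccccc1COc1ccc2c(c1)O[C@H](c1cc(OCc3ccccc3)c(OCc3ccccc3)c(OCc3ccccc3)c1)[C@@H](OCc1ccccc1)[C@@H]2OCc1ccccc1 | intermediate
5 | 3,4,5-tris(benzyloxy)benzaldehyde | O=Cc1cc(OCc2ccccc2)c(OCc2ccccc2)c(OCc2ccccc2)c1 | starting material
6 | 3,4,5-tris(benzyloxy)phenyl formate | O=COc1cc(OCc2ccccc2)c(OCc2ccccc2)c(OCc2ccccc2)c1 | intermediate
7 | 3,4,5-tris(benzyloxy)phenol | Oc1cc(OCc2ccccc2)c(OCc2ccccc2)c(OCc2ccccc2)c1 | intermediate
8 | 2-{(2R,3S,4S)-3,7-bis(benzyloxy)-2-[3,4,5-tris(benzyloxy)phenyl]chroman-4-yl}-3,4,5-tris(benzyloxy)phenol (2,3-trans-3,4-trans) | c1ccccc1COc1ccc2c(c1)O[C@H](c1cc(OCc3ccccc3)c(OCc3ccccc3)c(OCc3ccccc3)c1)[C@@H](OCc1ccccc1)[C@@H]2c1c(O)cc(OCc3ccccc3)c(OCc3ccccc3)c1OCc1ccccc1 | intermediate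
9 | trifluoromethanesulfonate of phenol 8 | c1ccccc1COc1ccc2c(c1)O[C@H](c1cc(OCc3ccccc3)c(OCc3ccccc3)c(OCc3ccccc3)c1)[C@@H](OCc1ccccc1)[C@@H]2c1c(OS(=O)(=O)C(F)(F)F)cc(OCc3ccccc3)c(OCc3ccccc3)c1OCc1ccccc1 | intermediate
10 | 2-{(2R,3S,4S)-3,7-bis(benzyloxy)-2-[3,4,5-tris(benzyloxy)phenyl]chroman-4-yl}-3,4,5-tris(benzyloxy)benzaldehyde | c1ccccc1COc1ccc2c(c1)O[C@H](c1cc(OCc3ccccc3)c(OCc3ccccc3)c(OCc3ccccc3)c1)[C@@H](OCc1ccccc1)[C@@H]2c1c(C=O)cc(OCc3ccccc3)c(OCc3ccccc3)c1OCc1ccccc1 | intermediate
11 | 1-[4-(benzyloxy)-2-hydroxyphenyl]ethanone | CC(=O)c1ccc(OCc2ccccc2)cc1O | starting material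
12 | (E)-1-[4-(benzyloxy)-2-hydroxyphenyl]-3-aryl-prop-2-en-1-one, aryl = the 2-[(2R,3S,4S)-flavan-4-yl]-3,4,5-tris(benzyloxy)phenyl group of 10 | c1ccccc1COc1ccc2c(c1)O[C@H](c1cc(OCc3ccccc3)c(OCc3ccccc3)c(OCc3ccccc3)c1)[C@@H](OCc1ccccc1)[C@@H]2c1c(/C=C/C(=O)c3ccc(OCc4ccccc4)cc3O)cc(OCc3ccccc3)c(OCc3ccccc3)c1OCc1ccccc1 | intermediate
13 | (E)-allylic alcohol from 12, 5-(benzyloxy)-2-(1-hydroxy-3-arylallyl)phenol, both epimers at the carbinol carbon | c1ccccc1COc1ccc2c(c1)O[C@H](c1cc(OCc3ccccc3)c(OCc3ccccc3)c(OCc3ccccc3)c1)[C@@H](OCc1ccccc1)[C@@H]2c1c(/C=C/C(O)c3ccc(OCc4ccccc4)cc3O)cc(OCc3ccccc3)c(OCc3ccccc3)c1OCc1ccccc1 | intermediate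
14 | o-quinone methide, 3-(benzyloxy)-6-[(E)-3-arylallylidene]cyclohexa-2,4-dien-1-one | c1ccccc1COc1ccc2c(c1)O[C@H](c1cc(OCc3ccccc3)c(OCc3ccccc3)c(OCc3ccccc3)c1)[C@@H](OCc1ccccc1)[C@@H]2c1c(/C=C/C=C3C=CC(OCc4ccccc4)=CC3=O)cc(OCc3ccccc3)c(OCc3ccccc3)c1OCc1ccccc1 | intermediate
15 | (2S)-7-(benzyloxy)-2-aryl-2H-chromene (flav-3-ene, aryl on the α face), aryl as in 12 | c1ccccc1COc1ccc2c(c1)O[C@H](c1cc(OCc3ccccc3)c(OCc3ccccc3)c(OCc3ccccc3)c1)[C@@H](OCc1ccccc1)[C@@H]2c1c([C@H]3Oc4cc(OCc5ccccc5)ccc4C=C3)cc(OCc3ccccc3)c(OCc3ccccc3)c1OCc1ccccc1 | intermediate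
16 | nona-O-benzyl ether of the target, lower unit (2R,3S,4S)-7-(benzyloxy)-2-arylchroman-3,4-diol (2,3-trans-3,4-cis) | c1ccccc1COc1ccc2c(c1)O[C@H](c1cc(OCc3ccccc3)c(OCc3ccccc3)c(OCc3ccccc3)c1)[C@@H](OCc1ccccc1)[C@@H]2c1c([C@H]3Oc4cc(OCc5ccccc5)ccc4[C@H](O)[C@@H]3O)cc(OCc3ccccc3)c(OCc3ccccc3)c1OCc1ccccc1 | intermediate
17 | robinetinidol-(4α→2')-(2R,3S,4S)-leucorobinetinidin, upper unit 2R,3S,4S, lower unit 2R,3S,4S | Oc1ccc2c(c1)O[C@H](c1cc(O)c(O)c(O)c1)[C@@H](O)[C@@H]2c1c([C@H]2Oc3cc(O)ccc3[C@H](O)[C@@H]2O)cc(O)c(O)c1O | target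

**Count.** Total steps: 11. Longest linear sequence: 10 (steps 1, 2 and 4 to 11, from 1).

**Steps most likely to fail**

Step 9. Facial selectivity at C2 may be poor. The catalyst may be overridden by the bulky stereogenic ortho-flavanyl group, or labile 13 may close without the catalyst.
The fallback sets out from 13 and comes back at 15. 1,1'-Carbonyldiimidazole (CH2Cl2, 0 °C) ties O1 and the C4 oxygen into the six-membered cyclic carbonate F1, a ring foreign to the target. Its acylated O1 can no longer trigger spontaneous closure. Pd2(dba)3 with a chiral phosphoramidite ligand (THF, rt) then ionises either C4 epimer with decarboxylation. The resulting π-allylpalladium phenoxide equilibrates by π-σ-π isomerisation and closes at C2 under ligand control (decarboxylative Tsuji–Trost allylic etherification).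

Step 6. Oxidative addition into the hindered, electron-rich triflate may be too slow under CO, so that hydrolysis or reduction of the triflate takes over.
The fallback sets out from 9 and comes back at 10. A CO-free Suzuki–Miyaura coupling (potassium vinyltrifluoroborate, Pd(OAc)2, SPhos, K3PO4, toluene–H2O, 90 °C) gives the styrene F2. Lemieux–Johnson cleavage (cat. OsO4, NaIO4, 2,6-lutidine, dioxane–H2O) then delivers the aldehyde.

Step 11. Over-reduction may occur. The benzylic C4–O bond of the lower unit may be hydrogenolysed while the slow secondary 3-O-benzyl ether of the upper unit is still being cleaved.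
The fallback sets out from 16 and comes back at 17.
- The cis-diol is first bridged with tBu2Si(OTf)2 and 2,6-lutidine (CH2Cl2, 0 °C) to the di-tert-butylsilylene derivative F3, whose bulk shields C4–O from the catalyst surface.
- Hydrogenolysis (H2, Pd(OH)2/C, EtOAc–THF) gives the free-phenolic silylene F4.
- Et3N·3HF (THF, 0 °C) then releases the diol under nearly neutral conditions.

**Further compounds**

F1 | step 9 | 7-(benzyloxy)-4-[(E)-2-arylvinyl]-4H-1,3-benzodioxin-2-one, both C4 epimers, aryl as in 12 | c1ccccc1COc1ccc2c(c1)O[C@H](c1cc(OCc3ccccc3)c(OCc3ccccc3)c(OCc3ccccc3)c1)[C@@H](OCc1ccccc1)[C@@H]2c1c(/C=C/C3OC(=O)Oc4cc(OCc5ccccc5)ccc34)cc(OCc3ccccc3)c(OCc3ccccc3)c1OCc1ccccc1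
F2 | step 6 | 2-[(2R,3S,4S)-flavan-4-yl]-3,4,5-tris(benzyloxy)styrene | c1ccccc1COc1ccc2c(c1)O[C@H](c1cc(OCc3ccccc3)c(OCc3ccccc3)c(OCc3ccccc3)c1)[C@@H](OCc1ccccc1)[C@@H]2c1c(C=C)cc(OCc3ccccc3)c(OCc3ccccc3)c1OCc1ccccc1
F3 | step 11 | 3,4-O-(di-tert-butylsilylene) derivative of 16 | c1ccccc1COc1ccc2c(c1)O[C@H](c1cc(OCc3ccccc3)c(OCc3ccccc3)c(OCc3ccccc3)c1)[C@@H](OCc1ccccc1)[C@@H]2c1c([C@H]3Oc4cc(OCc5ccccc5)ccc4[C@H](O[Si](C(C)(C)C)(C(C)(C)C)O5)[C@@H]35)cc(OCc3ccccc3)c(OCc3ccccc3)c1OCc1ccccc1
F4 | step 11 | 3,4-O-(di-tert-butylsilylene) derivative of 17 | Oc1ccc2c(c1)O[C@H](c1cc(O)c(O)c(O)c1)[C@@H](O)[C@@H]2c1c([C@H]3Oc4cc(O)ccc4[C@H](O[Si](C(C)(C)C)(C(C)(C)C)O5)[C@@H]35)cc(O)c(O)c1O
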